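The ratio I watch in this flask is reagent to substrate as charged, 1.50 to one, and it tells me what the flask can reach before I ask how fast it gets there.

    substrate + reagent → target (k1 = 110 M⁻¹ s⁻¹)
    substrate + reagent → isomer of the product (k2 = 340 M⁻¹ s⁻¹)
    substrate + reagent → second isomer (k3 = 30 M⁻¹ s⁻¹)

substrate 0.0020 M; reagent 3.00 mM; time 80 s

- at 80 s, what has stopped the reaction, if anything has (the reagent has run out first / all of the substrate has reacted / it is still moving)
- target at 80 s, in percent of the substrate charged
- isomer of the product at 80 s, in percent of the substrate charged

- the reaction counts as stopped when no species that holds the substrate changes by six tenths of a point or more over the second half of the time
- run time (flask): 80 s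

Each step spends one reagent per substrate, and the flask holds more reagent than substrate. So the substrate is the limiting reagent, and the flask can end with 33.3% of its reagent unused.

The three steps have the same two concentrations in their rates, so the reacting substrate divides between them as their constants do. The target's share, the constant of its step over the sum of the three constants, is 22.9%. The same sum gives the isomer of the product 70.8%. This share is the selectivity, and a yield is the share times the fraction of substrate that has reacted.

Now the speed. With reagent as charged, the substrate's half-life by the three steps together is 0.481 s, far shorter than the 80 s of the run. That is my weak link: the reagent falls as it works. Near the end it stands at its surplus of 1.00 mM, so I reckon again with that amount and get a half-life of 1.44 s. This is still far shorter than the run, and 55.6 such half-lives fit into it. I commit to full conversion, with the two shares as the yields.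

The forecast says all of the substrate has reacted, with 22.9% target and 70.8% isomer of the product, on the ground that “All three routes share the same concentration dependence”. The run gives all of the substrate has reacted, with 22.9% target and 70.8% isomer of the product. Substrate is down to 0.727% at 8.00 s, and reagent stands at 33.3% at 80.0 s.

The neighbour flask, with 0.0012 M of reagent and the rest as in the recipe, has 0.600 equiv of reagent, less than the substrate. In that neighbour flask the charge of reagent allows 60.0% of the substrate to react. Multiplying by the shares, I reckon 13.7% target and 42.5% isomer of the product. Its run gives 13.8% and 42.5%, with reagent at 0% at 80.0 s and 40% of the substrate still there.

The rate constants stand for no real mixture; the rest is arithmetic.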